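The half-life of substrate by the coupling step, 2.4 min with the whole partner charge counted as present, is far shorter than the 25 h of the run, so for this flask we ask how far it goes rather than how fast.

    substrate + coupling partner → target (k1 = 0.50 /M/min)
    2 coupling partner → side product (k2 = 0.0076 /M/min)

substrate 0.58 M; coupling partner 0.580 M (in portions, 2); time 25 h; the portions of coupling partner follow each other after 80 s, the first at the start

- where a step has two of a species, its rate is k times that concentration squared, and two are used at each turn
- the reaction counts as stopped when no species that holds the substrate changes by six tenths of a point or more over the second half of the time
- run time (flask): 25 h

- which holds at 25 h: what has brought the reaction to rest, or that it has not come to rest (all of the substrate has reacted / the coupling partner has run out first / it is still moving)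
- share of the substrate used up at 25 h
- target at 25 h, in percent of the substrate charged

Let a be the substrate left and b the coupling partner left, both as fractions of the substrate charge. We reckon as if both portions stood there from the start, though the second comes after 80 s. In fractions of the charge per unit time, the two rates are:

coupling: 0.290 /min · a · b
side step, partner used: 0.00882 /min · b · b

The side step starts slower. When a and b both fall by a factor of 10, each rate falls by 2 powers of ten, so their quotient holds. That quotient at equal a and b, the partner burnt per partner coupled, is the loss ratio:

L = 2 · 0.0076 /M/min / 0.50 /M/min = 0.0304

Partner used per substrate used is therefore 1 + L·b/a, which integrates to

(1 − L) · b = a − L · a^L

The partner, our limiting reagent, tends to zero as a approaches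

log10 a = −1.52 / 0.970 = −1.56
a = 2.72%

Near that a the coupling is pseudo-first-order in b, and b dies away with a time constant of roughly 1/(rate constant · a) = 2.11 h, which is shorter than the run. We commit to the partner running out first, at 97.3% conversion.

The forecast also says the coupling partner has run out first, with 97.3% conversion and 97.3% target, since the partner's loss “leaves it just short”.

The simulation of this flask gives 97.5% conversion and 97.5% target: the coupling partner has run out first, with 0% of it left. Substrate stands at 2.5% against our 2.72%, and this flask still shows 2.50% at 250 h. In the neighbouring flask with 0.35 M of coupling partner, b starts at 0.603, and the same integration with the same L gives, with b now standing for that starting value,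

a = (1 − b · (1 − L))^(1/(1 − L)) = 40.4%

That neighbouring flask ends with 40.3% of its substrate left.

(The numbers of this flask are assumed; the run is a simulation.)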